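## Structural features

- The target is a diarylmethane. One aryl unit is a 6-hydroxy-8-methoxy-3-methylisocoumarin: ring B is the benzene ring, ring C is the fused α-pyranone (C1 carbonyl, O2, C3 with its methyl, C4–H). A CH2 bridge at C5 links it to ring A.
- Ring A is a benzene ring whose bridge carbon is flanked by OMe and by CH2OMe, with a free OH para to the bridge.
- There is no stereocentre, so every question is one of regiochemistry.
- Ring B is pentasubstituted (only C7–H is left). Two pairs of like oxygens must be told apart: OMe at C8 versus OH at C6, and the ortho OMe versus the para OH of ring A.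
- Fragile groups are:
  - the enol lactone of ring C (hydroxide, amines, hydrides);
  - the electron-rich doubly benzylic CH2 (oxidants);
  - the benzylic methyl ether (strong Lewis acids, hydrogenolysis);
  - the C8 methoxy peri to the carbonyl (boron halides);
  - the free phenols.
- The real difficulty is building ring C at C4a, which sits beside the benzyl-bearing C5, without touching the other oxygenated positions.
- The key step uses the fact that, in the ring B benzoic acid, the carboxyl carbon on C8a has a single ortho C–H, at C4a, because C8 carries OMe. Ring C then needs only C4 and C3 (with its methyl), which an acetyl-substituted sulfoxonium ylide supplies as one carbene carbon and one ketone carbon.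

## Logic of the disconnections

**20 ⇒ 19.** The two phenolic O–H bonds are traced back to O–CH2OMe acetals. The phenols must be masked through the basic and organometallic steps. This adds one step but keeps every earlier intermediate non-acidic and easy to handle. The forward step must be acidic and mild, because the lactone of ring C does not tolerate base or nucleophiles.

**19 ⇒ 14 + 17.** The C4a–C4 and O2–C3 bonds are cut, which removes ring C entirely. This is the strategic cut: it turns a fused bicyclic lactone into a plain benzoic acid and a three-carbon ylide. The carboxyl group of 14 serves twice, as directing group and as the ring oxygen/carbonyl of the lactone. The forward step must metalate the one ortho C–H of 14 although it is crowded by the C5 benzyl group, and must leave two acetals intact.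

**17 ⇒ 15.** The bond between the ylide carbon and the acetyl carbon is cut, giving the parent sulfoxonium salt and an acetyl donor. The forward step needs two equivalents of the parent ylide, one as nucleophile and one as base.

**14 ⇒ 13.** The carboxyl O–H is traced back to a methyl ester. The acid has to be masked during the bridge-forming step, where a diazo intermediate would alkylate a free acid. The forward step is a saponification with a work-up mild enough for the acetals.

**13 ⇒ 9 + 5.** The bond between the bridge CH2 and C5 of ring B is cut. This divides the molecule into two benzene rings of similar size. The bridge carbon is the formyl carbon of 9 and the ring B partner is a boronic acid. An electron-rich benzylic halide or benzylzinc carrying an ortho methoxymethyl group is avoided: such a halide would ionise easily and be captured by the neighbouring ether oxygen. The forward step must intercept a diazo intermediate with the boronic acid faster than either partner decays.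

**5 ⇒ 4 ⇒ 3 ⇒ 2 ⇒ 1.** In turn the C5–B bond, the O2–CH3 bond, the O4–acetal bond and the C5–Br bond are removed. The order uses the innate bias of the resorcylate: bromination goes to C5, the non-chelated 4-hydroxyl is protected first, and the chelated 2-hydroxyl is methylated last. Each forward step needs only that bias.

**9 ⇒ 8 ⇒ 7 ⇒ 6.** The aryl–CH2OMe bond, the O–S bond of the triflate and the O4–acetal bond are removed. In 6 the three oxygens are already distinct: one is methylated, one is chelated to the formyl group and one is free and para. The ring A pattern therefore follows from the starting material and not from an electrophilic substitution with two competing ortho sites. The forward sequence needs one sp2–sp3 cross-coupling of a primary alkoxymethyl group.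

## Other disconnections considered

**Alternative 1:** aryne insertion into a malonate.
- Cut: C4a–C4 and C8a–C1, with ring C left open.
- Forward key step: CsF converts the ortho-silylaryl triflate A2 into the C4a–C8a aryne. The anion of dimethyl malonate A3 adds at C4a, and the aryl anion at C8a attacks an ester carbonyl, giving the homophthalate A1 after fragmentation.
- In favour: no transition metal and no acid near the acetals, which is better than the chosen plan on that point. The C8 methoxy group steers the nucleophile to the remote aryne carbon, C4a, so the regiochemistry is electronically assisted.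
- Against: attack at C4a is next to the benzyl-bearing C5, so sterics oppose the electronic preference. A2 is a benzene with five substituents including adjacent silyl and triflate groups, and would take longer to make than 14. A1 still lacks C3 and its methyl; ring C would need ester hydrolysis, C-acetylation at C4, decarboxylation and lactonisation.
- Comparison: both plans form C4a–C4 at the same crowded carbon and are equal there. The aryne route uses the C8 methoxy as a director, the chosen route uses it as a blocking group. In step economy the alternative is worse, because its key step closes no ring and leaves three to four operations where the chosen plan has one.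

**Alternative 2:** biomimetic aldol aromatisation.
- Cut: the C4a–C8a bond, with ring B made from an open chain.
- Forward key step: Et3N and then acid make the nucleophilic dioxinone carbon of the diketo-dioxinone A5 (future C8a) add to the C4a ketone. Dehydration gives the benzodioxinone A4.
- In favour: ring B is built with every substituent already placed by the chain, so there is no aromatic substitution and no crowded C–H metalation. This is better than the chosen plan on that point. The masked acetonyl group for ring C is already present. The conditions are mild and metal-free.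
- Against: A5 must be assembled by C-benzylation of the central diketone carbon with a ring A benzylic electrophile, which is the labile type of electrophile the chosen plan avoids. A5 is a polycarbonyl compound prone to retro-Claisen cleavage and premature cyclisation. In A4 the C6 oxygen is free and the C8 oxygen is tied up in the dioxinone, the opposite of what the target needs. Protection at C6, dioxinone opening, methylation at C8, lactonisation and desilylation must follow.
- Comparison: the mechanism is a polar aldol against an organometallic C–H insertion; both are sound. In step count and in handling of intermediates the alternative is clearly longer. On site selectivity in ring B it is the better of the two.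

**Alternative 3:** pyranopyrandione plus siloxyalkyne.
- Cut: C4a–C5 and C6–C7.
- Forward key step: heating the pyranopyrandione A7 with the siloxyalkyne A8 should give a [4+2] adduct across the 4-methoxy-2-pyranone ring. Loss of CO2 then gives A6, the bis(triisopropylsilyl) ether of the target.
- In favour: this is the most convergent plan. Ring C arrives intact and ring B is formed with all substituents in one step. The polarity is matched: the nucleophilic benzyl-bearing alkyne carbon meets the electrophilic ring-fusion carbon that becomes C4a. A6 is one deprotection from the target, equal to the chosen plan after the key step, and no C–H activation is needed.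
- Against: A8 would have to be made by ynolate chemistry on a homologated ring A fragment, and such alkynes are sensitive to moisture and heat (rearrangement to a silylketene, [2+2] pathways). The cycloaddition with CO2 loss needs a temperature at which A8 may not survive. A7 has two pyranone rings, and only one must act as the diene.
- Comparison: on convergence and on the number of steps after the key step it is equal or better. On the robustness of the coupling partner and on the thermal window it is weaker than the chosen plan, which uses a bench-stable ylide and a plain carboxylic acid.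

Key step: step 11

Assumption: 2,4-dihydroxy-6-methoxybenzaldehyde (6) and potassium (methoxymethyl)trifluoroborate are treated as catalogue chemicals, like 1 and 15.

Remark: the locants and SMILES of 14, 17, 18 and 19 were compared atom by atom with 20 and agree, so no structure needed correction. The precursor design differs from the obvious benzylzinc/aryl bromide union in three ways: the ring A oxygen pattern comes from 6, no benzylic halide is made, and the key step is run in an acetate buffer to protect the acetals.

## Steps

Step 1
Reactants: 1 methyl 2,4-dihydroxybenzoate
Product: 2 methyl 5-bromo-2,4-dihydroxybenzoate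
Conditions: Br2 (1.0 equiv), AcOH, rt
Reagents that add atoms: bromine, BrBr
Why: Electrophilic aromatic bromination; C5 is ortho to the 4-hydroxyl, para to the 2-hydroxyl and less crowded than C3 between the two hydroxyls, so one equivalent of bromine should take C5, as is usual in the resorcylic acid series.

Step 2
Reactants: 2 methyl 5-bromo-2,4-dihydroxybenzoate
Product: 3 methyl 5-bromo-2-hydroxy-4-(methoxymethoxy)benzoate
Conditions: MOMCl (1.1 equiv), iPr2NEt, CH2Cl2, 0 °C
Reagents that add atoms: chloromethyl methyl ether, COCCl
Why: Selective O-alkylation; the 2-hydroxyl is held in a hydrogen bond to the ester carbonyl, while the 4-hydroxyl (para to the ester, ortho to bromine) is free and more acidic, so it alone should react with one equivalent.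

Step 3
Reactants: 3 methyl 5-bromo-2-hydroxy-4-(methoxymethoxy)benzoate
Product: 4 methyl 5-bromo-2-methoxy-4-(methoxymethoxy)benzoate
Conditions: MeI, K2CO3, DMF, 50 °C
Reagents that add atoms: iodomethane, CI
Why: Williamson ether synthesis on the remaining chelated phenol; carbonate in a dipolar aprotic solvent with mild heating overcomes the hydrogen bond, and the acetal and the ester are inert.

Step 4
Reactants: 4 methyl 5-bromo-2-methoxy-4-(methoxymethoxy)benzoate
Product: 5 [4-methoxy-5-(methoxycarbonyl)-2-(methoxymethoxy)phenyl]boronic acid
Conditions: B2(OH)4 (1.5 equiv), chloro(2-dicyclohexylphosphino-2′,4′,6′-triisopropyl-1,1′-biphenyl)[2-(2′-amino-1,1′-biphenyl)]palladium (second-generation XPhos palladacycle, divalent palladium, 1 mol %), XPhos (2 mol %), KOAc (3 equiv), MeOH, 60 °C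
Reagents that add atoms: tetrahydroxydiboron, OB(O)B(O)O
Why: Miyaura-type borylation of an aryl bromide with tetrahydroxydiboron gives the free boronic acid that step 8 needs; methanol cannot scramble the methyl ester, and acetate is too weak a base to harm the ester or the acetal.

Step 5
Reactants: 6 2,4-dihydroxy-6-methoxybenzaldehyde
Product: 7 2-hydroxy-6-methoxy-4-(methoxymethoxy)benzaldehyde
Conditions: MOMCl (1.05 equiv), iPr2NEt, CH2Cl2, 0 °C
Reagents that add atoms: chloromethyl methyl ether, COCCl
Why: Same principle as step 2; the 2-hydroxyl is hydrogen-bonded to the formyl group and the para 4-hydroxyl is the more acidic, so mono-protection should go to O4, which fixes which ring A oxygen ends as the free phenol.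

Step 6
Reactants: 7 2-hydroxy-6-methoxy-4-(methoxymethoxy)benzaldehyde
Product: 8 2-formyl-3-methoxy-5-(methoxymethoxy)phenyl trifluoromethanesulfonate
Conditions: PhNTf2, K2CO3, DMF, rt
Reagents that add atoms: N-phenylbis(trifluoromethanesulfonimide), O=S(=O)(N(c1ccccc1)S(=O)(=O)C(F)(F)F)C(F)(F)F
Why: O-Sulfonylation of the phenoxide with a mild triflyl donor under carbonate; no acid is generated that could open the acetal, and triflates of salicylaldehydes are routinely made this way.

Step 7
Reactants: 8 2-formyl-3-methoxy-5-(methoxymethoxy)phenyl trifluoromethanesulfonate
Product: 9 2-methoxy-6-(methoxymethyl)-4-(methoxymethoxy)benzaldehyde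
Conditions: MeOCH2BF3K (1.5 equiv), Pd(OAc)2 (5 mol %), RuPhos (10 mol %), Cs2CO3 (3 equiv), 1,4-dioxane/H2O 10:1, 100 °C
Reagents that add atoms: potassium (methoxymethyl)trifluoroborate, COC[B-](F)(F)F.[K+]
Why: Suzuki–Miyaura sp2–sp3 coupling of an aryl triflate with an alkoxymethyl trifluoroborate; the ortho formyl group speeds oxidative addition, the bulky electron-rich phosphine drives the slow transfer and reductive elimination of a primary alkyl group that has no β-hydrogen, and the aldehyde cannot enolise.

Step 8
Reactants: 9 2-methoxy-6-(methoxymethyl)-4-(methoxymethoxy)benzaldehyde; 5 [4-methoxy-5-(methoxycarbonyl)-2-(methoxymethoxy)phenyl]boronic acid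
Product: 13 methyl 2-methoxy-4-(methoxymethoxy)-5-{[2-methoxy-6-(methoxymethyl)-4-(methoxymethoxy)phenyl]methyl}benzoate, via tosylhydrazone 10 (not isolated), via aryldiazomethane 11 (not isolated), via diarylmethylboronic acid 12 (not isolated)
Conditions: TsNHNH2 (1.0 equiv), 1,4-dioxane, 80 °C; then 5 (1.5 equiv), K2CO3 (2 equiv), 110 °C
Reagents that add atoms: none
Why: Barluenga reductive coupling of a tosylhydrazone with a boronic acid: base converts 10 into 11 (Bamford–Stevens), the boronic acid adds to the diazo carbon and its aryl group shifts from boron to carbon with loss of N2 to give 12, whose benzylic C–B bond is protonated in the same pot; no metal and no benzylic halide are involved, and the ester, acetals and ethers are spectators.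

Step 9
Reactants: 13 methyl 2-methoxy-4-(methoxymethoxy)-5-{[2-methoxy-6-(methoxymethyl)-4-(methoxymethoxy)phenyl]methyl}benzoate
Product: 14 2-methoxy-4-(methoxymethoxy)-5-{[2-methoxy-6-(methoxymethyl)-4-(methoxymethoxy)phenyl]methyl}benzoic acid
Conditions: LiOH·H2O, THF/MeOH/H2O, 50 °C; then 1 M HCl to pH 4, 0 °C
Reagents that add atoms: lithium hydroxide, [Li+].[OH-]
Why: Saponification of the aryl methyl ester by acyl–oxygen cleavage; acetals and methyl ethers are stable to hydroxide, and cold acidification only to pH 4 spares the acetals.

Step 10
Reactants: 15 trimethylsulfoxonium iodide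
Product: 17 dimethylsulfoxonium 2-oxopropylide, via dimethylsulfoxonium methylide 16 (not isolated)
Conditions: KOtBu, THF, reflux; then AcCl (0.5 equiv relative to 16), 0 °C to rt
Reagents that add atoms: acetyl chloride, CC(Cl)=O
Why: The Corey–Chaykovsky ylide 16 is C-acylated by the acid chloride and a second equivalent of 16 deprotonates the acylsulfoxonium salt, giving the carbonyl-stabilised ylide 17, which should be a storable solid.

Step 11
Reactants: 14 2-methoxy-4-(methoxymethoxy)-5-{[2-methoxy-6-(methoxymethyl)-4-(methoxymethoxy)phenyl]methyl}benzoic acid; 17 dimethylsulfoxonium 2-oxopropylide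
Product: 19 8-methoxy-6-(methoxymethoxy)-5-{[2-methoxy-6-(methoxymethyl)-4-(methoxymethoxy)phenyl]methyl}-3-methyl-1H-isochromen-1-one, via keto acid 18 (not isolated)
Conditions: 17 (2 equiv), [Cp*RhCl2]2 (4 mol %), AgSbF6 (16 mol %), NaOAc (0.5 equiv), AcOH (2 equiv), ClCH2CH2Cl, 80 °C, N2
Reagents that add atoms: none
Why: AgSbF6 removes chloride from [Cp*RhCl2]2 to give a cationic Cp*Rh species (trivalent rhodium); the carboxylate of 14 binds and its only ortho C–H, at C4a, is cleaved by concerted metalation–deprotonation to a five-membered rhodacycle. Ylide 17 then binds through carbon, dimethyl sulfoxide leaves to give a rhodium carbene, and migratory insertion of the aryl group forms the C4a–C4 bond; protonation by AcOH releases keto acid 18 and returns the catalyst. The carboxyl oxygen of 18 adds to the ketone carbonyl (6-exo-trig) and the adduct loses water under acid catalysis, placing the C3=C4 double bond in ring C. The closest known reaction type is the rhodium-catalysed ortho C–H functionalisation and annulation of benzoic acids with acyl sulfoxonium ylides to 3-substituted isocoumarins. No stereocentre is formed. Site selectivity is structural: C8 carries OMe, so C4a–H is the only C–H the carboxylate can deliver the metal to, and the bridge CH2 would need a larger and less favoured metallacycle; the two-carbon unit has no regiochemistry to control because the carbene carbon must become C4 and the acetyl carbon C3. The NaOAc/AcOH buffer is meant to keep free HSbF6 from building up so that both acetals survive; if one were lost, the product would still converge on 20 in step 12.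

Step 12
Reactants: 19 8-methoxy-6-(methoxymethoxy)-5-{[2-methoxy-6-(methoxymethyl)-4-(methoxymethoxy)phenyl]methyl}-3-methyl-1H-isochromen-1-one
Product: 20 6-hydroxy-5-{[4-hydroxy-2-methoxy-6-(methoxymethyl)phenyl]methyl}-8-methoxy-3-methyl-1H-isochromen-1-one
Conditions: HCl (about 1 M) in MeOH, rt to 40 °C
Reagents that add atoms: none
Why: Acid-catalysed acetal exchange with methanol removes both methoxymethyl groups as dimethoxymethane; the lactone, the aryl methyl ethers and the benzylic methyl ether (meta to both ring A oxygens, and regenerated by the solvent in any case) should be stable to dilute methanolic HCl.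

## Compound list

1 | methyl 2,4-dihydroxybenzoate | COC(=O)c1ccc(O)cc1O | starting material
2 | methyl 5-bromo-2,4-dihydroxybenzoate | COC(=O)c1cc(Br)c(O)cc1O | intermediate
3 | methyl 5-bromo-2-hydroxy-4-(methoxymethoxy)benzoate | COC(=O)c1cc(Br)c(OCOC)cc1O | intermediate
4 | methyl 5-bromo-2-methoxy-4-(methoxymethoxy)benzoate | COC(=O)c1cc(Br)c(OCOC)cc1OC | intermediate
5 | [4-methoxy-5-(methoxycarbonyl)-2-(methoxymethoxy)phenyl]boronic acid | COC(=O)c1cc(B(O)O)c(OCOC)cc1OC | intermediate
6 | 2,4-dihydroxy-6-methoxybenzaldehyde | COc1cc(O)cc(O)c1C=O | starting material
7 | 2-hydroxy-6-methoxy-4-(methoxymethoxy)benzaldehyde | COCOc1cc(O)c(C=O)c(OC)c1 | intermediate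
8 | 2-formyl-3-methoxy-5-(methoxymethoxy)phenyl trifluoromethanesulfonate | COCOc1cc(OC)c(C=O)c(OS(=O)(=O)C(F)(F)F)c1 | intermediate
9 | 2-methoxy-6-(methoxymethyl)-4-(methoxymethoxy)benzaldehyde | COCOc1cc(OC)c(C=O)c(COC)c1 | intermediate
10 | (E)-N′-{[2-methoxy-6-(methoxymethyl)-4-(methoxymethoxy)phenyl]methylidene}-4-methylbenzenesulfonohydrazide, formed in the flask | COCOc1cc(OC)c(/C=N/NS(=O)(=O)c2ccc(C)cc2)c(COC)c1 | intermediate
11 | 2-(diazomethyl)-1-methoxy-3-(methoxymethyl)-5-(methoxymethoxy)benzene, formed in the flask | COCOc1cc(OC)c(C=[N+]=[N-])c(COC)c1 | intermediate
12 | {[4-methoxy-5-(methoxycarbonyl)-2-(methoxymethoxy)phenyl][2-methoxy-6-(methoxymethyl)-4-(methoxymethoxy)phenyl]methyl}boronic acid, racemic, formed in the flask | COCOc1cc(OC)c(C(B(O)O)c2cc(C(=O)OC)c(OC)cc2OCOC)c(COC)c1 | intermediate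
13 | methyl 2-methoxy-4-(methoxymethoxy)-5-{[2-methoxy-6-(methoxymethyl)-4-(methoxymethoxy)phenyl]methyl}benzoate | COCOc1cc(OC)c(C(=O)OC)cc1Cc1c(COC)cc(OCOC)cc1OC | intermediate
14 | 2-methoxy-4-(methoxymethoxy)-5-{[2-methoxy-6-(methoxymethyl)-4-(methoxymethoxy)phenyl]methyl}benzoic acid | COCOc1cc(OC)c(C(=O)O)cc1Cc1c(COC)cc(OCOC)cc1OC | intermediate
15 | trimethylsulfoxonium iodide | C[S+](C)(C)=O.[I-] | starting material
16 | dimethylsulfoxonium methylide, formed in the flask | C=S(C)(C)=O | intermediate
17 | dimethylsulfoxonium 2-oxopropylide | CC(=O)C=S(C)(C)=O | intermediate
18 | 2-methoxy-4-(methoxymethoxy)-5-{[2-methoxy-6-(methoxymethyl)-4-(methoxymethoxy)phenyl]methyl}-6-(2-oxopropyl)benzoic acid, formed in the flask | COCOc1cc(OC)c(C(=O)O)c(CC(C)=O)c1Cc1c(COC)cc(OCOC)cc1OC | intermediate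
19 | 8-methoxy-6-(methoxymethoxy)-5-{[2-methoxy-6-(methoxymethyl)-4-(methoxymethoxy)phenyl]methyl}-3-methyl-1H-isochromen-1-one | COCc1cc(OCOC)cc(OC)c1Cc1c(OCOC)cc(OC)c2c(=O)oc(C)cc12 | intermediate
20 | 6-hydroxy-5-{[4-hydroxy-2-methoxy-6-(methoxymethyl)phenyl]methyl}-8-methoxy-3-methyl-1H-isochromen-1-one | COCc1cc(O)cc(OC)c1Cc1c(O)cc(OC)c2c(=O)oc(C)cc12 | target

## Step count and least certain steps

Total: 12 steps. Longest linear sequence: 8 steps (1, 2, 3, 4, 8, 9, 11, 12, from compound 1). The ring A branch (steps 5 to 7) and the ylide (step 10) are convergent.

**Step 11 (key step).**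
- Risk: metalation at C4a–H, crowded by the C5 benzyl group, may be slow. Protonation and decay of the ylide, or acid-promoted loss of an acetal, could then outrun the annulation. The cyclodehydration could also stall at the keto acid stage in the buffered medium.
- Mitigation: loss of an acetal is tolerable because step 12 removes both anyway.
- Fallback: a two-stage route from 14. Ruthenium-catalysed carboxylate-directed ortho C–H allylation ([Ru(p-cymene)Cl2]2, K3PO4, allyl acetate, 50–60 °C) should give 2-methoxy-4-(methoxymethoxy)-5-{[2-methoxy-6-(methoxymethyl)-4-(methoxymethoxy)phenyl]methyl}-6-(prop-2-en-1-yl)benzoic acid F1. Wacker-type oxidative lactonisation (PdCl2(MeCN)2, 1,4-benzoquinone, Na2CO3, THF) then proceeds by oxypalladation, β-hydride elimination and shift of the double bond into the ring, and returns to the route at 19. The allyl partner is stable to the medium and can be used in large excess.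

**Step 8.**
- Risk: protodeboronation of the ortho-alkoxy boronic acid under carbonate at 110 °C before it captures the diazo intermediate. The diazo compound may also lose N2 thermally, with capture of the carbene by the neighbouring methoxymethyl oxygen, or form an azine.
- Fallback: from 9, reduction with NaBH4 in MeOH should give [2-methoxy-6-(methoxymethyl)-4-(methoxymethoxy)phenyl]methanol F2. Methyl chloroformate and pyridine convert it into [2-methoxy-6-(methoxymethyl)-4-(methoxymethoxy)phenyl]methyl methyl carbonate F3, which is far less prone to ionise than a halide. A palladium-catalysed benzylic Suzuki coupling with 5 ([Pd(η3-C3H5)Cl]2, 1,5-bis(diphenylphosphino)pentane, K2CO3, DMF, 80 °C) returns to the route at 13.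

**Step 7.**
- Risk: slow boron-to-palladium transfer of the alkoxymethyl group. This would leave time for hydrolysis of the formyl-activated triflate by aqueous carbonate and for protodeboronation of the reagent.
- Fallback: from 8, a Stille coupling with tributyl(methoxymethyl)stannane (Pd(PPh3)4, LiCl, 1,4-dioxane, 100 °C) returns to the route at 9. The tin-to-palladium transfer needs neither base nor water. It changes the organometallic partner and makes no new compound (F0).

**Step 4.**
- Risk: reduction of the C–Br bond instead of borylation, or Suzuki homocoupling of the new boronic acid with unreacted bromide.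
- Fallback: from 4, borylation with B2pin2 (Pd(dppf)Cl2, KOAc, 1,4-dioxane, 90 °C) should give methyl 2-methoxy-4-(methoxymethoxy)-5-(4,4,5,5-tetramethyl-1,3,2-dioxaborolan-2-yl)benzoate F4. The pinacol ester is inert to homocoupling under acetate. Oxidative cleavage of the pinacol (NaIO4, NH4OAc, acetone/H2O, rt) returns to the route at 5.

## Further compounds

F1 | step 11 | 2-methoxy-4-(methoxymethoxy)-5-{[2-methoxy-6-(methoxymethyl)-4-(methoxymethoxy)phenyl]methyl}-6-(prop-2-en-1-yl)benzoic acid | COCOc1cc(OC)c(C(=O)O)c(CC=C)c1Cc1c(COC)cc(OCOC)cc1OC
F2 | step 8 | [2-methoxy-6-(methoxymethyl)-4-(methoxymethoxy)phenyl]methanol | COCOc1cc(OC)c(CO)c(COC)c1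
F3 | step 8 | [2-methoxy-6-(methoxymethyl)-4-(methoxymethoxy)phenyl]methyl methyl carbonate | COCOc1cc(OC)c(COC(=O)OC)c(COC)c1
F0 | step 7 | none | none
F4 | step 4 | methyl 2-methoxy-4-(methoxymethoxy)-5-(4,4,5,5-tetramethyl-1,3,2-dioxaborolan-2-yl)benzoate | COC(=O)c1cc(B2OC(C)(C)C(C)(C)O2)c(OCOC)cc1OC
A1 | alternative 1 | methyl 2-(2-methoxy-2-oxoethyl)-6-methoxy-4-(methoxymethoxy)-3-{[2-methoxy-6-(methoxymethyl)-4-(methoxymethoxy)phenyl]methyl}benzoate | COCOc1cc(OC)c(C(=O)OC)c(CC(=O)OC)c1Cc1c(COC)cc(OCOC)cc1OC
A2 | alternative 1 | 3-methoxy-5-(methoxymethoxy)-6-{[2-methoxy-6-(methoxymethyl)-4-(methoxymethoxy)phenyl]methyl}-2-(trimethylsilyl)phenyl trifluoromethanesulfonate | COCOc1cc(OC)c([Si](C)(C)C)c(OS(=O)(=O)C(F)(F)F)c1Cc1c(COC)cc(OCOC)cc1OC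
A3 | alternative 1 | dimethyl malonate | COC(=O)CC(=O)OC
A4 | alternative 2 | 7-hydroxy-6-{[2-methoxy-6-(methoxymethyl)-4-(triisopropylsilyloxy)phenyl]methyl}-2,2-dimethyl-5-[(2-methyl-1,3-dioxolan-2-yl)methyl]-4H-1,3-benzodioxin-4-one | CC1(C)OC(=O)c2c(O1)cc(O)c(Cc3c(COC)cc(O[Si](C(C)C)(C(C)C)C(C)C)cc3OC)c2CC2(C)OCCO2
A5 | alternative 2 | 6-[3-{[2-methoxy-6-(methoxymethyl)-4-(triisopropylsilyloxy)phenyl]methyl}-5-(2-methyl-1,3-dioxolan-2-yl)-2,4-dioxopentyl]-2,2-dimethyl-4H-1,3-dioxin-4-one | CC1(C)OC(=O)C=C(CC(=O)C(Cc2c(COC)cc(O[Si](C(C)C)(C(C)C)C(C)C)cc2OC)C(=O)CC2(C)OCCO2)O1
A6 | alternative 3 | 8-methoxy-5-{[2-methoxy-6-(methoxymethyl)-4-(triisopropylsilyloxy)phenyl]methyl}-3-methyl-6-(triisopropylsilyloxy)-1H-isochromen-1-one | COCc1cc(O[Si](C(C)C)(C(C)C)C(C)C)cc(OC)c1Cc1c(O[Si](C(C)C)(C(C)C)C(C)C)cc(OC)c2c(=O)oc(C)cc12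
A7 | alternative 3 | 4-methoxy-7-methylpyrano[4,3-b]pyran-2,5-dione | COc1cc(=O)oc2cc(C)oc(=O)c12
A8 | alternative 3 | triisopropyl({3-[2-methoxy-6-(methoxymethyl)-4-(triisopropylsilyloxy)phenyl]prop-1-yn-1-yl}oxy)silane | COCc1cc(O[Si](C(C)C)(C(C)C)C(C)C)cc(OC)c1CC#CO[Si](C(C)C)(C(C)C)C(C)C
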